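I follow free X rather than J in this flask, and I read it at the asked time.

L 2.0 M; Q 1.00 equiv; time 4.0 min

    E ⇌ D (K1 = 0.209, k1 = 0.00296 /s)
    Q.X.Q → J (k2 = 0.0656 /s)
    Q + X.Q ⇌ Q.X.Q (K3 = 0.491 /M, k3 = 0.00168 /M/s)
    X + Q → X.Q (k4 = 0.00317 /M/s)
    X + Q ⇌ E (K5 = 0.227 /M, k5 = 0.00164 /M/s)
    L ⇌ X, rate k6*(cs6 - [X]) while solid is left; crystals form when [X] > cs6 (cs6 = 1.2 M, k6 = 0.00426 /s)

* the J standing at 4.0 min, as a percentage of the L charged
* concentration of X in solution at 4.0 min, in percent of saturation

Q is charged at 2.00 M, and I hold it there for this reckoning. As drain on X I count the uptake into X.Q, pseudo-first-order with constant 0.00634 /s; X + Q to E takes X as well, and I leave it out of this rough reckoning as a simplification. Free X then climbs towards 0.482 M, the level at which dissolution equals uptake into X.Q with Q held at its charge; I call this the free-X plateau. The climb has a time constant of 1.57 min, so at 4.0 min X stands at 37.0 % of saturation. Q.X.Q passes on to J with a half-life of 0.18 min, shorter than the run, so I count each addition of Q to X.Q as one J. X.Q growing at the plateau's uptake rate after that lag gives 5.45 % of the L charged as J, which is my figure for the yield: 5.45 %.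

The forecast gives 4.3 % and 36 %, holding that “J is limited by the slow second addition of Q to X.Q”; its J lies below mine.

The simulation gives 3.58 % and 36.9 %, so the forecast stands within the margins on both.

At 4.00 min the flask holds X.Q at 14.7 % of the L charged, more than J at 3.58 %, and X.Q is being made 2.99 times as fast as it is used up, each step taken net, so the thing to watch is X.Q climbing. For the neighbour flask left until 6.0 min, the plateau and its time constant give X at 23.6 % of the L charged, and that flask holds 27.1 %, with its Q down to 54 % of its charge.

The constants used here come from no measurement; the flask was simulated.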